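**Remarks on the chemistry (assumptions and changes)**

- The structures were checked against the target. The C2 descriptor is (S) in the open-chain alcohol 15, the flavan 16 and the target 20, because the CIP order O > aryl > CH2 > H is the same in all three; no structural error was found.
- One design change is made to the key-step precursor: the C4 oxygen carries a triisopropylsilyl (TIPS) group, not tert-butyldimethylsilyl. A smaller silyl group on the more hindered oxygen of a 1,3-diol would be prone to a 1,5 O-to-O shift onto the C2 alkoxide under the basic coupling conditions. That would free the C4 alkoxide, which can chelate palladium and undergo beta-hydride elimination.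
- The C4 centre is made racemic and both epimers are carried together, since C4 ends as the carbonyl carbon.
- "Prenyl" means 3-methylbut-2-en-1-yl throughout.

## Structural features

The target is a flavanone: a benzene ring A fused to a dihydropyranone ring C (chroman-4-one), with a second benzene ring B attached to C2 through the single bond C2–C1'. Ring A is substituted at every carbon except C6: hydroxyl at C5 (hydrogen-bonded to the C4 carbonyl), methoxy at C7, prenyl at C8 and the ring oxygen O1 at C8a; ring B carries hydroxyl at C3' and methoxy at C4'. C2 is the only stereocentre, (S), with no neighbouring centre to relay or check its configuration. It is fragile in two ways: base opens ring C by expelling the O1 phenoxide from the C3 enolate (chalcone formation), and acid can ionise C2–O1 because the cation is para-methoxybenzylic. The prenyl alkene rules out hydrogenation, strong protic acid and careless use of boranes or electrophiles, and the two phenols must be distinguished from the two aryl methyl ethers. The real difficulties are to set C2 as one enantiomer and leave it undisturbed, and to place the prenyl group at C8 and not at C6. The key step exploits the fact that O1 bridges an sp2 carbon of ring A (C8a) and C2: closing ring C by forming O1–C8a on the arene lets the C2–O bond be made earlier as an ordinary secondary alcohol and never broken. C8a lies between C8 (prenyl) and C4a, so a leaving group there has no ortho hydrogen.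

## Logic of the disconnections

20 ⇒ 19 ⇒ 18. The O–H bonds at C3' and C5 are traced back to a methoxymethyl ether and a methyl ether. Free phenols would interfere with the enolate and palladium chemistry. The C5 methyl ether can be distinguished from those at C7 and C4' only once the C4 carbonyl is present to form a six-membered chelate. The gain is that 18 contains only ethers and one ketone. The forward step needs a Lewis acid mild enough not to open C2–O1 and a short acid treatment that spares the alkene.

18 ⇒ 17 ⇒ 16. The C4 carbonyl is traced back to a carbinol and then to its silyl ether. A flavanone would not survive the base of the ring closure, whereas a silyl-protected carbinol does, and its configuration is irrelevant. The forward steps need fluoride deprotection and a neutral oxidation that touches neither the alkene nor C2.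

16 ⇒ 15. The O1–C8a bond is cut, opening ring C to an acyclic secondary alcohol tethered to an aryl triflate. This is the strategic cut: the stereochemical problem shrinks to one carbinol centre, and the bond formed in the forward direction is at an aromatic carbon. The forward step must favour C–O reductive elimination over beta-hydride elimination and must keep the silyl group on the C4 oxygen.

15 ⇒ 14 ⇒ 13. The C2–H bond is cut, giving an aryl alkyl ketone. This substrate class is the best case for catalytic enantioselective reduction. The gain is that all chirality comes from a catalyst. The forward step needs catalyst control that overrides the remote C4 centre, and a hydride source that leaves the alkene alone.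

13 ⇒ 12 ⇒ 11 ⇒ 10 + 7. The O–Si bond is removed and then the C3–C4 bond is cut by a retro-aldol. This divides the skeleton into two aromatic halves of similar size joined at the three-carbon bridge. The forward step is a kinetically controlled addition to a hindered aldehyde that must avoid retro-aldol, dehydration and sulfonyl transfer.

10 ⇒ 9 ⇒ 8. The enolate and the O–CH2OCH3 bond are traced back to a commercial ketone; the only demand is clean O-alkylation.

7 ⇒ 6 ⇒ 5 ⇒ 4. The O–S bond and the C4a–CHO bond are cut. The phenol oxygen first directs formylation to its single free ortho carbon and then becomes the leaving group, so one oxygen serves twice. The forward formylation must be ortho-specific and non-acidic because of the neighbouring prenyl group.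

4 ⇒ 3 + 2, and 3 ⇒ 1. The aryl–prenyl bond at C8 is cut. Because 1 is symmetric, both ortho carbons are equivalent and the later formylation fixes the prenyl group at C8. The forward step must favour ortho C-alkylation over O-alkylation and para attack.

## Other disconnections considered

Alternative 1: The cut is C2–C3, with ring C seen as a rearranged acetal. The precursor is the racemic 2-aryl-4-methylene-4H-1,3-benzodioxine A1 (5-OTBS, 7-OMe, 8-prenyl, TBS-protected ring B). A chiral acid would ionise its C2–O3 bond and the tethered enol carbon would recombine with the oxocarbenium carbon (Petasis–Ferrier type) to give the bis-silyl flavanone A2.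
- In its favour: the C2–C3 bond, the C4 ketone and the stereocentre arise in one event, and a racemic acetal is funnelled to one enantiomer because ionisation erases the stereocentre. C4 arrives at the ketone level, so no protection or redox steps at C4 are needed, and one fluoride step would finish the synthesis. On step economy it is better than the chosen plan.
- Against it: face selection in an aryl-stabilised oxocarbenium held only as an ion pair with a chiral counter-anion is an unproven demand for this substrate class. The same acid can re-ionise the para-methoxybenzylic C2–O1 bond of A2 and threatens the prenyl alkene. A1 needs methylenation of a benzodioxinone (for example with Cp2TiMe2) and a ring A whose two ortho oxygens are already differentiated; otherwise the 6-prenyl isomer forms.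
- Comparison: the chosen plan sets C2 by ketone reduction with a predictable sense and then breaks no bond to C2. It obtains the C5/C8a oxygen differentiation automatically from the formyl and triflate positions. It is longer but uses established reaction types only.

Alternative 2: The cut is C7–C8, with ring A built last. The precursor is the (S)-dihydropyranone A3, carrying a methyl malonyl group on C4a and a 4-methylpent-3-enyl chain on C8a. The extended enolate at C8 would acylate the ester carbon C7 (Claisen/Dieckmann type) and the new ring would enolise to the 5,7-dihydroxy flavanone A4.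
- In its favour: the prenyl position is fixed by the carbon chain, with no C- versus O-alkylation issue, which is better than step 1 of the chosen plan. C2 could be set on a simple dihydropyranone by a catalytic asymmetric hetero-Diels–Alder reaction, which is equal in reliability to a ketone reduction.
- Against it: the most acidic protons of A3 are the malonyl CH2 and C3–H, not C8–H, so the C8 enolate needs a polyanion under strong base. The C3 enolate can expel O1 from C2, opening the ring and destroying the stereocentre. A4 has two free phenols and needs a further selective 7-O-methylation under base. A3 itself takes many steps to assemble.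
- Comparison: the chosen plan never exposes a C4 carbonyl with the C2–O1 bond to base, and it is shorter.

Alternative 3: The cut is C4–C4a. The (S)-3-aryl-3-aryloxypropanoic acid A5 would be activated at the carboxyl carbon and closed by intramolecular Friedel–Crafts acylation to A6, which has the same constitution and configuration as 18.
- In its favour: the regiochemistry is unambiguous, since C4a is the only free carbon ortho to the ether oxygen and is activated by both methoxy groups. The ketone level is reached directly, the aryl partner is 4 of the chosen route, and the endgame is identical. On paper it is shorter, so on step economy it is the better plan.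
- Against it: the aryl ether bond at C2 must be made at the benzylic carbon, for instance by Mitsunobu inversion with the hindered phenol 4, which is the ionisation-prone situation. Under acylating acid A5 can lose the phenol by beta-elimination to a cinnamic acid or ionise at C2. The acylium ion or the acid can attack the prenyl alkene, and the methoxymethyl group is labile.
- Comparison: the two plans are equal from 18 onward. The difference is mechanistic: the chosen plan makes O1–C8a at an sp2 carbon under base, whereas this one makes and then stresses the C2–O bond under acid.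

Key step: step 8

## Route

Step 1
Reactants: 1 3,5-dimethoxyphenol; 2 prenyl bromide (1-bromo-3-methylbut-2-ene)
Product: 4 3,5-dimethoxy-2-prenylphenol, via sodium 3,5-dimethoxyphenoxide 3 (not isolated)
Conditions: NaH, toluene, 0 °C to rt; then 2, rt; neutral work-up
Reagents that add atoms: none
Why: Ortho C-alkylation of an alkali phenoxide by an allylic halide in a non-polar solvent: the sodium ion stays on oxygen and delivers the bromide to the adjacent carbon, and both ortho carbons of 1 are equivalent, so one C-prenyl phenol is expected beside separable O-alkylated and dialkylated material.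

Step 2
Reactants: 4 3,5-dimethoxy-2-prenylphenol
Product: 6 2-hydroxy-4,6-dimethoxy-3-prenylbenzaldehyde, via ortho-hydroxymethyl phenol 5 (not isolated)
Conditions: MgCl2, Et3N, (CH2O)n, MeCN, reflux; cold dilute HCl work-up
Reagents that add atoms: paraformaldehyde (formaldehyde source), C=O
Why: Magnesium-mediated ortho-formylation (Casnati–Skattebøl): the magnesium phenoxide delivers formaldehyde only to the ortho carbon, C6 is the single free one, and the hydroxymethyl intermediate is oxidised in the flask by hydride transfer to a second formaldehyde; the basic medium spares the prenyl group, which acidic formylation conditions would cyclise onto the phenol.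

Step 3
Reactants: 6 2-hydroxy-4,6-dimethoxy-3-prenylbenzaldehyde
Product: 7 2-formyl-3,5-dimethoxy-6-prenylphenyl trifluoromethanesulfonate
Conditions: Tf2O, pyridine, CH2Cl2, 0 °C
Reagents that add atoms: trifluoromethanesulfonic anhydride, O=S(=O)(OS(=O)(=O)C(F)(F)F)C(F)(F)F
Why: O-Sulfonylation of a phenol; it installs the leaving group for the ring closure, masks the phenol for the enolate chemistry and makes the formyl group more electrophilic.

Step 4
Reactants: 8 3'-hydroxy-4'-methoxyacetophenone
Product: 9 4'-methoxy-3'-(methoxymethoxy)acetophenone
Conditions: MOMCl, iPr2NEt, CH2Cl2, 0 °C to rt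
Reagents that add atoms: chloromethyl methyl ether, COCCl
Why: Williamson-type O-alkylation of a phenol with an alpha-chloro ether; the methoxymethyl ether tolerates enolate, borane, palladium, fluoride and oxidation chemistry and is removed by mild acid at the end.

Step 5
Reactants: 9 4'-methoxy-3'-(methoxymethoxy)acetophenone; 7 2-formyl-3,5-dimethoxy-6-prenylphenyl trifluoromethanesulfonate
Product: 12 racemic 2-{1-hydroxy-3-[4-methoxy-3-(methoxymethoxy)phenyl]-3-oxopropyl}-3,5-dimethoxy-6-prenylphenyl trifluoromethanesulfonate, via lithium enolate 10 (not isolated), via lithium aldolate 11 (not isolated)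
Conditions: LiN(iPr)2, THF, −78 °C; then 7, −78 °C; AcOH/THF quench at −78 °C
Reagents that add atoms: none
Why: Directed (crossed) aldol addition: the ketone is fully deprotonated before the non-enolisable aldehyde is added, and the triflate carbon has no ortho hydrogen, so aryne formation and anionic thia-Fries rearrangement are excluded; the new C4 centre is formed racemic on purpose because it is oxidised later.

Step 6
Reactants: 12 racemic beta-hydroxy ketone
Product: 13 racemic 2-{3-[4-methoxy-3-(methoxymethoxy)phenyl]-3-oxo-1-[(triisopropylsilyl)oxy]propyl}-3,5-dimethoxy-6-prenylphenyl trifluoromethanesulfonate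
Conditions: TIPSOTf, 2,6-lutidine, CH2Cl2, −78 to 0 °C
Reagents that add atoms: triisopropylsilyl trifluoromethanesulfonate, CC(C)[Si](OS(=O)(=O)C(F)(F)F)(C(C)C)C(C)C
Why: Silylation of a hindered secondary alcohol with a silyl triflate and a hindered pyridine base, conditions too mild for retro-aldol or dehydration; the triisopropylsilyl group blunts 1,3-induction in the next step and should not migrate later to the C2 alkoxide.

Step 7
Reactants: 13 racemic silyloxy ketone
Product: 15 2-{(3S)-3-hydroxy-3-[4-methoxy-3-(methoxymethoxy)phenyl]-1-[(triisopropylsilyl)oxy]propyl}-3,5-dimethoxy-6-prenylphenyl trifluoromethanesulfonate (both C1 epimers), via catecholboronate ester 14 (not isolated)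
Conditions: (R)-2-methyl-CBS-oxazaborolidine (0.2 equiv), catecholborane, toluene, −78 °C; then MeOH, aq. Na2CO3
Reagents that add atoms: none
Why: Corey–Bakshi–Shibata reduction: the (R)-oxazaborolidine binds the ketone with the aryl group as the large substituent and delivers hydride to the face that gives the (S)-carbinol, the established sense for aryl alkyl ketones; the bulky non-chelating silyl ether should leave the catalyst in control in both C1 epimers, and catecholborane at low temperature does not hydroborate the trisubstituted alkene.

Step 8
Reactants: 15 (3S)-hydroxy aryl triflate (both C1 epimers)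
Product: 16 (2S)-5,7-dimethoxy-2-[4-methoxy-3-(methoxymethoxy)phenyl]-8-prenyl-4-[(triisopropylsilyl)oxy]chroman (both C4 epimers)
Conditions: Pd(OAc)2 (5 mol %), 2-(di-tert-butylphosphino)-1,1'-binaphthyl (6 mol %), Cs2CO3, toluene, 70 °C
Reagents that add atoms: none
Why: This is a Buchwald–Hartwig-type C–O coupling, the palladium-catalysed intramolecular etherification of aryl halides and sulfonates with secondary alcohols that is established for chromans. Pd(OAc)2 is reduced in the flask to zerovalent palladium, which as a monophosphine complex adds oxidatively to the C8a–OTf bond; the C2 hydroxyl then binds, Cs2CO3 deprotonates it, and C–O reductive elimination from the seven-membered oxapalladacycle forms O1–C8a. Ring C closes as a six-membered ring by attack of the tethered oxygen on the aryl carbon, formally a 6-exo closure with the breaking C–Pd bond outside the new ring. No stereocentre is created: C2 stays (S) because its C–O bond is not involved, and both C4 epimers give the same ring. Reductive elimination must outrun beta-hydride elimination of the benzylic palladium alkoxide; the bulky electron-rich di-tert-butylphosphine and the crowding of C8a by its two ortho substituents both favour reductive elimination. The triflate must survive the base, which carbonate in toluene allows, and the absence of an ortho hydrogen rules out aryne formation. The triisopropylsilyl group keeps the C4 oxygen off palladium and, unlike a smaller silyl group, should not shift to the C2 alkoxide. The trisubstituted prenyl alkene could insert into the aryl–palladium bond only by forming a four-membered ring, so Heck-type side reactions are not expected.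

Step 9
Reactants: 16 (2S)-flavan silyl ether (both C4 epimers)
Product: 17 (2S)-5,7-dimethoxy-2-[4-methoxy-3-(methoxymethoxy)phenyl]-8-prenylchroman-4-ol (both C4 epimers)
Conditions: Bu4NF, THF, 0 °C to rt; NH4Cl work-up
Reagents that add atoms: none
Why: Fluoride-induced silyl ether cleavage driven by the Si–F bond; the medium is basic, as the acid-sensitive flavan-4-ol requires, and no carbonyl is present yet, so C2 cannot epimerise.

Step 10
Reactants: 17 (2S)-flavan-4-ol (both C4 epimers)
Product: 18 (2S)-5,7-dimethoxy-2-[4-methoxy-3-(methoxymethoxy)phenyl]-8-prenylchroman-4-one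
Conditions: Dess–Martin periodinane, NaHCO3, CH2Cl2, 0 °C to rt
Reagents that add atoms: none
Why: Dess–Martin oxidation of a secondary benzylic alcohol under buffered near-neutral conditions; both C4 epimers converge on one ketone, and the alkene, the electron-rich rings and C2 (not alpha to the new carbonyl) are untouched.

Step 11
Reactants: 18 (2S)-trimethoxy methoxymethyl flavanone
Product: 20 (2S)-5-hydroxy-2-(3-hydroxy-4-methoxyphenyl)-7-methoxy-8-prenylchroman-4-one (target), via 5-hydroxy methoxymethyl ether 19 (not isolated)
Conditions: MgI2·OEt2, toluene/Et2O, 60 °C; then 3 M HCl, MeOH, 45 °C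
Reagents that add atoms: none
Why: Chelation-controlled ether cleavage followed by acetal hydrolysis: magnesium binds the C4 carbonyl and the peri 5-methoxy oxygen in a six-membered chelate and iodide removes that methyl group by SN2 attack, while the 7- and 4'-methoxy groups lack this activation; dilute HCl in methanol then transfers the methoxymethyl group to the solvent. Neither operation forms or breaks a bond at C2, and no phenol sits next to the prenyl group, so acid-induced chroman formation is not possible.

## Compound list

1 | 3,5-dimethoxyphenol | COc1cc(O)cc(OC)c1 | starting material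
2 | prenyl bromide (1-bromo-3-methylbut-2-ene) | CC(C)=CCBr | starting material
3 | sodium 3,5-dimethoxyphenoxide | COc1cc([O-])cc(OC)c1.[Na+] | intermediate (not isolated)
4 | 3,5-dimethoxy-2-prenylphenol | COc1cc(O)c(CC=C(C)C)c(OC)c1 | intermediate
5 | 2-(hydroxymethyl)-3,5-dimethoxy-6-prenylphenol (as its magnesium phenoxide) | COc1cc(OC)c(CC=C(C)C)c(O)c1CO | intermediate (not isolated)
6 | 2-hydroxy-4,6-dimethoxy-3-prenylbenzaldehyde | COc1cc(OC)c(CC=C(C)C)c(O)c1C=O | intermediate
7 | 2-formyl-3,5-dimethoxy-6-prenylphenyl trifluoromethanesulfonate | COc1cc(OC)c(CC=C(C)C)c(OS(=O)(=O)C(F)(F)F)c1C=O | intermediate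
8 | 3'-hydroxy-4'-methoxyacetophenone | COc1ccc(C(C)=O)cc1O | starting material
9 | 4'-methoxy-3'-(methoxymethoxy)acetophenone | COCOc1cc(C(C)=O)ccc1OC | intermediate
10 | lithium enolate of 9 | [Li+].[O-]C(=C)c1ccc(OC)c(OCOC)c1 | intermediate (not isolated)
11 | lithium aldolate of 12 (racemic) | [Li+].[O-]C(CC(=O)c1ccc(OC)c(OCOC)c1)c1c(OC)cc(OC)c(CC=C(C)C)c1OS(=O)(=O)C(F)(F)F | intermediate (not isolated)
12 | 2-{1-hydroxy-3-[4-methoxy-3-(methoxymethoxy)phenyl]-3-oxopropyl}-3,5-dimethoxy-6-prenylphenyl trifluoromethanesulfonate (racemic) | COCOc1cc(ccc1OC)C(=O)CC(O)c1c(OC)cc(OC)c(CC=C(C)C)c1OS(=O)(=O)C(F)(F)F | intermediate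
13 | 2-{3-[4-methoxy-3-(methoxymethoxy)phenyl]-3-oxo-1-[(triisopropylsilyl)oxy]propyl}-3,5-dimethoxy-6-prenylphenyl trifluoromethanesulfonate (racemic) | COCOc1cc(ccc1OC)C(=O)CC(O[Si](C(C)C)(C(C)C)C(C)C)c1c(OC)cc(OC)c(CC=C(C)C)c1OS(=O)(=O)C(F)(F)F | intermediate
14 | catecholboronate ester of 15 (S at the carbinol carbon, both C1 epimers) | COc1ccc([C@@H](OB2Oc3ccccc3O2)CC(O[Si](C(C)C)(C(C)C)C(C)C)c2c(OC)cc(OC)c(CC=C(C)C)c2OS(=O)(=O)C(F)(F)F)cc1OCOC | intermediate (not isolated)
15 | 2-{(3S)-3-hydroxy-3-[4-methoxy-3-(methoxymethoxy)phenyl]-1-[(triisopropylsilyl)oxy]propyl}-3,5-dimethoxy-6-prenylphenyl trifluoromethanesulfonate (both C1 epimers) | COc1ccc([C@@H](O)CC(O[Si](C(C)C)(C(C)C)C(C)C)c2c(OC)cc(OC)c(CC=C(C)C)c2OS(=O)(=O)C(F)(F)F)cc1OCOC | intermediate (key-step precursor)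
16 | (2S)-5,7-dimethoxy-2-[4-methoxy-3-(methoxymethoxy)phenyl]-8-prenyl-4-[(triisopropylsilyl)oxy]chroman (both C4 epimers) | COc1ccc([C@@H]2CC(O[Si](C(C)C)(C(C)C)C(C)C)c3c(OC)cc(OC)c(CC=C(C)C)c3O2)cc1OCOC | intermediate (key-step product)
17 | (2S)-5,7-dimethoxy-2-[4-methoxy-3-(methoxymethoxy)phenyl]-8-prenylchroman-4-ol (both C4 epimers) | COc1ccc([C@@H]2CC(O)c3c(OC)cc(OC)c(CC=C(C)C)c3O2)cc1OCOC | intermediate
18 | (2S)-5,7-dimethoxy-2-[4-methoxy-3-(methoxymethoxy)phenyl]-8-prenylchroman-4-one | COc1ccc([C@@H]2CC(=O)c3c(OC)cc(OC)c(CC=C(C)C)c3O2)cc1OCOC | intermediate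
19 | (2S)-5-hydroxy-7-methoxy-2-[4-methoxy-3-(methoxymethoxy)phenyl]-8-prenylchroman-4-one | COc1ccc([C@@H]2CC(=O)c3c(O)cc(OC)c(CC=C(C)C)c3O2)cc1OCOC | intermediate (not isolated)
20 | (2S)-5-hydroxy-2-(3-hydroxy-4-methoxyphenyl)-7-methoxy-8-prenylchroman-4-one (CNP0228678.1) | COc1ccc([C@@H]2CC(=O)c3c(O)cc(OC)c(CC=C(C)C)c3O2)cc1O | target

## Step count and least certain steps

Total: 11 steps. Longest linear sequence: 10 steps (steps 1–3 and 5–11, from 1); step 4 is the only step of the second branch.

**Step 8 (key step).** The most likely failures are beta-hydride elimination from the benzylic palladium alkoxide (which reduces off the triflate and oxidises C2), cleavage of the triflate S–O bond by base, and slow oxidative addition at the crowded C8a. The fallback closes the other ether bond, O1–C2, with inversion. It sets out from 13 and returns at 16.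
- 13 is reduced with (S)-2-methyl-CBS-oxazaborolidine and catecholborane, through the (R)-configured catecholboronate ester F1, to the (3R)-hydroxy aryl triflate F2.
- The triflate is cleaved with Et4NOH in aqueous dioxane to the (3R)-hydroxy phenol F3.
- Mitsunobu cyclisation (PPh3, DIAD, THF, 0 °C) lets the phenol oxygen displace the activated C2 oxygen with inversion, giving 16.
- The weakness of this fallback is partial ionisation of the para-methoxybenzylic oxyphosphonium ion, which is why it is not the main plan.

**Step 1.** O-Alkylation, double alkylation and SN2' attack (giving the 1,1-dimethylallyl isomer) may compete with ortho C-alkylation. The fallback sets out from 1 and returns at 4.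
- 1 is O-allylated (allyl bromide, K2CO3, acetone) to allyl 3,5-dimethoxyphenyl ether F4.
- Thermal aromatic Claisen rearrangement (N,N-diethylaniline, 190 °C) can give only 2-allyl-3,5-dimethoxyphenol F5, because both ortho carbons are equivalent.
- Cross-metathesis with 2-methyl-2-butene (second-generation Grubbs catalyst, RuCl2(H2IMes)(PCy3)(=CHPh), CH2Cl2, 40 °C) converts allyl to prenyl and gives 4.

**Step 5.** Retro-aldol cleavage or dehydration of the aldolate on warming, and transfer of the triflyl group from the aryl oxygen to the neighbouring alkoxide, are the likely failures; all stem from the free alkoxide. The fallback sets out from 10 and returns at 12.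
- Enolate 10 is trapped with Me3SiCl to give the trimethylsilyl enol ether F6.
- A Mukaiyama aldol addition of F6 to 7 (BF3·OEt2, CH2Cl2, −78 °C, NaHCO3 work-up) gives 12 without a basic aldolate.

**Step 11.** Reversible opening of ring C at C2–O1 under the Lewis acid (eroding enantiopurity), addition of HX to the prenyl alkene, and incomplete discrimination between the methoxy groups are the risks. The fallback differentiates the C5 oxygen before the stereocentre exists, so no Lewis acid meets the flavanone. It sets out from 7 and returns at 20.
- The methoxy group ortho to the formyl group of 7 is cleaved under chelation control (MgI2·OEt2, toluene/Et2O, 60 °C) to 2-formyl-3-hydroxy-5-methoxy-6-prenylphenyl triflate F7.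
- F7 is protected (MOMCl, iPr2NEt) as 2-formyl-5-methoxy-3-(methoxymethoxy)-6-prenylphenyl triflate F8.
- F8 is taken through the operations of steps 5–10 unchanged: addition of 10 gives the lithium aldolate F9 and the hydroxy ketone F10; silylation gives the TIPS ether F11; CBS reduction gives, through the boronate F12, the (3S)-alcohol F13; palladium-catalysed closure gives the flavan F14; desilylation gives the flavan-4-ol F15; oxidation gives the 5,3'-bis(methoxymethyl) flavanone F16.
- One treatment with 3 M HCl in MeOH removes both acetals and gives 20.

## Further compounds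

F1 | step 8 | catecholboronate ester of F2 (R at the carbinol carbon, both C1 epimers) | COc1ccc([C@H](OB2Oc3ccccc3O2)CC(O[Si](C(C)C)(C(C)C)C(C)C)c2c(OC)cc(OC)c(CC=C(C)C)c2OS(=O)(=O)C(F)(F)F)cc1OCOC
F2 | step 8 | 2-{(3R)-3-hydroxy-3-[4-methoxy-3-(methoxymethoxy)phenyl]-1-[(triisopropylsilyl)oxy]propyl}-3,5-dimethoxy-6-prenylphenyl trifluoromethanesulfonate (both C1 epimers) | COc1ccc([C@H](O)CC(O[Si](C(C)C)(C(C)C)C(C)C)c2c(OC)cc(OC)c(CC=C(C)C)c2OS(=O)(=O)C(F)(F)F)cc1OCOC
F3 | step 8 | 2-{(3R)-3-hydroxy-3-[4-methoxy-3-(methoxymethoxy)phenyl]-1-[(triisopropylsilyl)oxy]propyl}-3,5-dimethoxy-6-prenylphenol (both C1 epimers) | COc1ccc([C@H](O)CC(O[Si](C(C)C)(C(C)C)C(C)C)c2c(OC)cc(OC)c(CC=C(C)C)c2O)cc1OCOC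
F4 | step 1 | allyl 3,5-dimethoxyphenyl ether | C=CCOc1cc(OC)cc(OC)c1
F5 | step 1 | 2-allyl-3,5-dimethoxyphenol | C=CCc1c(O)cc(OC)cc1OC
F6 | step 5 | {1-[4-methoxy-3-(methoxymethoxy)phenyl]ethenyloxy}trimethylsilane | C=C(O[Si](C)(C)C)c1ccc(OC)c(OCOC)c1
F7 | step 11 | 2-formyl-3-hydroxy-5-methoxy-6-prenylphenyl trifluoromethanesulfonate | COc1cc(O)c(C=O)c(OS(=O)(=O)C(F)(F)F)c1CC=C(C)C
F8 | step 11 | 2-formyl-5-methoxy-3-(methoxymethoxy)-6-prenylphenyl trifluoromethanesulfonate | COCOc1cc(OC)c(CC=C(C)C)c(OS(=O)(=O)C(F)(F)F)c1C=O
F9 | step 11 | lithium aldolate of F10 (racemic) | [Li+].[O-]C(CC(=O)c1ccc(OC)c(OCOC)c1)c1c(OCOC)cc(OC)c(CC=C(C)C)c1OS(=O)(=O)C(F)(F)F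
F10 | step 11 | 2-{1-hydroxy-3-[4-methoxy-3-(methoxymethoxy)phenyl]-3-oxopropyl}-5-methoxy-3-(methoxymethoxy)-6-prenylphenyl trifluoromethanesulfonate (racemic) | COCOc1cc(ccc1OC)C(=O)CC(O)c1c(OCOC)cc(OC)c(CC=C(C)C)c1OS(=O)(=O)C(F)(F)F
F11 | step 11 | triisopropylsilyl ether of F10 (racemic) | COCOc1cc(ccc1OC)C(=O)CC(O[Si](C(C)C)(C(C)C)C(C)C)c1c(OCOC)cc(OC)c(CC=C(C)C)c1OS(=O)(=O)C(F)(F)F
F12 | step 11 | catecholboronate ester of F13 (S at the carbinol carbon, both C1 epimers) | COc1ccc([C@@H](OB2Oc3ccccc3O2)CC(O[Si](C(C)C)(C(C)C)C(C)C)c2c(OCOC)cc(OC)c(CC=C(C)C)c2OS(=O)(=O)C(F)(F)F)cc1OCOC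
F13 | step 11 | 2-{(3S)-3-hydroxy-3-[4-methoxy-3-(methoxymethoxy)phenyl]-1-[(triisopropylsilyl)oxy]propyl}-5-methoxy-3-(methoxymethoxy)-6-prenylphenyl trifluoromethanesulfonate (both C1 epimers) | COc1ccc([C@@H](O)CC(O[Si](C(C)C)(C(C)C)C(C)C)c2c(OCOC)cc(OC)c(CC=C(C)C)c2OS(=O)(=O)C(F)(F)F)cc1OCOC
F14 | step 11 | (2S)-7-methoxy-5-(methoxymethoxy)-2-[4-methoxy-3-(methoxymethoxy)phenyl]-8-prenyl-4-[(triisopropylsilyl)oxy]chroman (both C4 epimers) | COc1ccc([C@@H]2CC(O[Si](C(C)C)(C(C)C)C(C)C)c3c(OCOC)cc(OC)c(CC=C(C)C)c3O2)cc1OCOC
F15 | step 11 | (2S)-7-methoxy-5-(methoxymethoxy)-2-[4-methoxy-3-(methoxymethoxy)phenyl]-8-prenylchroman-4-ol (both C4 epimers) | COc1ccc([C@@H]2CC(O)c3c(OCOC)cc(OC)c(CC=C(C)C)c3O2)cc1OCOC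
F16 | step 11 | (2S)-7-methoxy-5-(methoxymethoxy)-2-[4-methoxy-3-(methoxymethoxy)phenyl]-8-prenylchroman-4-one | COc1ccc([C@@H]2CC(=O)c3c(OCOC)cc(OC)c(CC=C(C)C)c3O2)cc1OCOC
A1 | alternative 1 | racemic 5-(tert-butyldimethylsilyloxy)-2-[3-(tert-butyldimethylsilyloxy)-4-methoxyphenyl]-7-methoxy-4-methylene-8-prenyl-4H-1,3-benzodioxine | C=C1OC(c2ccc(OC)c(O[Si](C)(C)C(C)(C)C)c2)Oc2c(CC=C(C)C)c(OC)cc(O[Si](C)(C)C(C)(C)C)c12
A2 | alternative 1 | (2S)-5,3'-bis-O-(tert-butyldimethylsilyl) ether of the target | COc1ccc([C@@H]2CC(=O)c3c(O[Si](C)(C)C(C)(C)C)cc(OC)c(CC=C(C)C)c3O2)cc1O[Si](C)(C)C(C)(C)C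
A3 | alternative 2 | methyl 3-{(2S)-2-[4-methoxy-3-(methoxymethoxy)phenyl]-6-(4-methylpent-3-en-1-yl)-4-oxo-3,4-dihydro-2H-pyran-5-yl}-3-oxopropanoate | COc1ccc([C@@H]2CC(=O)C(C(=O)CC(=O)OC)=C(CCC=C(C)C)O2)cc1OCOC
A4 | alternative 2 | (2S)-5,7-dihydroxy-4'-methoxy-3'-(methoxymethoxy)-8-prenylflavanone | COc1ccc([C@@H]2CC(=O)c3c(O)cc(O)c(CC=C(C)C)c3O2)cc1OCOC
A5 | alternative 3 | (3S)-3-(3,5-dimethoxy-2-prenylphenoxy)-3-[4-methoxy-3-(methoxymethoxy)phenyl]propanoic acid | COc1ccc([C@H](CC(=O)O)Oc2cc(OC)cc(OC)c2CC=C(C)C)cc1OCOC
A6 | alternative 3 | (2S)-5,7,4'-trimethoxy-3'-(methoxymethoxy)-8-prenylflavanone (same structure as 18) | COc1ccc([C@@H]2CC(=O)c3c(OC)cc(OC)c(CC=C(C)C)c3O2)cc1OCOC
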